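**Retrosynthetic overview**

1. The strategy rests on ring D, a benzene with oxygen on C1 and C4 (para) and the CH2CH2 link to ring C on C2. A methoxy(vinyl)carbene chromium complex (C4, C5, C6), a terminal alkyne (C2, C3) and one CO ligand (C1) give exactly this pattern as a 2-alkyl-4-methoxyphenol.
2. Target ⇐ quinone (H2/Pd: quinone reduction and O-debenzylation of ring B) ⇐ ring D 4-methoxyphenol (CAN) ⇐ Dötz benzannulation of the carbene complex with a 4-arylbut-1-yne (bonds C3–C4, C1–C2, C1–C6).
3. Alkyne ⇐ aldehyde (Ohira–Bestmann) ⇐ methyl ester (DIBAL-H) ⇐ Ullmann C–O coupling of the ring A–B bromide with methyl 3-(4-hydroxyphenyl)propanoate (ring C).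
4. Ring A–B bromide ⇐ Wittig olefination and diimide reduction from O-benzylated 3-bromo-4-hydroxybenzaldehyde; carbene complex ⇐ Cr(CO)6, vinyllithium and MeOTf.
5. Rings A, B and C are bought as benzenes; ring D is the only ring formed (step 8).

Key step: step 8

Remark: the target has no stereocentre, stereogenic axis or C=C bond, so it is achiral and "single enantiomer" asks for no stereocontrol. The SMILES therefore carry no stereodescriptors; stilbene 5 is used as an E/Z mixture that converges in step 3.

**Route**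

Step 1
Reactants: 1 3-bromo-4-hydroxybenzaldehyde
Product: 2 4-(benzyloxy)-3-bromobenzaldehyde
Conditions: BnBr, K2CO3, DMF, rt
Reagents that add atoms: benzyl bromide (BrCc1ccccc1)
Why: Williamson ether synthesis; the phenoxide, acidified by the para-formyl and ortho-bromo groups, should be alkylated cleanly on oxygen.

Step 2
Reactants: 2 4-(benzyloxy)-3-bromobenzaldehyde; 3 (3-methoxybenzyl)triphenylphosphonium chloride
Product: 5 1-(benzyloxy)-2-bromo-4-[2-(3-methoxyphenyl)ethenyl]benzene (E/Z mixture), via phosphorus ylide 4 (not isolated)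
Conditions: KOtBu, THF, 0 °C; then 2, 0 °C → rt
Reagents that add atoms: none
Why: Wittig olefination with a semi-stabilised benzylic ylide joins rings A and B; the E/Z mixture is of no consequence because the double bond is saturated in step 3.

Step 3
Reactants: 5 1-(benzyloxy)-2-bromo-4-[2-(3-methoxyphenyl)ethenyl]benzene
Product: 6 1-(benzyloxy)-2-bromo-4-[2-(3-methoxyphenyl)ethyl]benzene
Conditions: TsNHNH2 (excess, in portions), NaOAc, DME/H2O, reflux
Reagents that add atoms: none
Why: Diimide reduction delivers H2 to the C=C bond by a concerted syn transfer and should leave the aryl bromide and benzyl ether intact, which Pd-catalysed hydrogenation would not.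

Step 4
Reactants: 6 1-(benzyloxy)-2-bromo-4-[2-(3-methoxyphenyl)ethyl]benzene; 7 methyl 3-(4-hydroxyphenyl)propanoate
Product: 8 methyl 3-(4-{2-(benzyloxy)-5-[2-(3-methoxyphenyl)ethyl]phenoxy}phenyl)propanoate
Conditions: CuI (10 mol %), N,N-dimethylglycine·HCl (30 mol %), Cs2CO3, dioxane, 100 °C
Reagents that add atoms: none
Why: Ligand-accelerated Ullmann diaryl ether synthesis couples the aryl bromide with the unhindered para-alkylphenol at a temperature that the methyl ester and benzyl ether should tolerate.

Step 5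
Reactants: 8 methyl 3-(4-{2-(benzyloxy)-5-[2-(3-methoxyphenyl)ethyl]phenoxy}phenyl)propanoate
Product: 10 3-(4-{2-(benzyloxy)-5-[2-(3-methoxyphenyl)ethyl]phenoxy}phenyl)propanal, via aluminium hemiacetal 9 (not isolated)
Conditions: DIBAL-H (1.1 equiv), CH2Cl2, −78 °C; MeOH quench, aq. Rochelle salt
Reagents that add atoms: none
Why: Partial ester reduction with DIBAL-H; at −78 °C the tetrahedral aluminium hemiacetal 9 persists and releases the aldehyde only on hydrolysis, which limits over-reduction.

Step 6
Reactants: 10 3-(4-{2-(benzyloxy)-5-[2-(3-methoxyphenyl)ethyl]phenoxy}phenyl)propanal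
Product: 11 1-(benzyloxy)-2-[4-(but-3-yn-1-yl)phenoxy]-4-[2-(3-methoxyphenyl)ethyl]benzene
Conditions: Ohira–Bestmann reagent, K2CO3, MeOH/THF, 0 °C → rt
Reagents that add atoms: dimethyl (1-diazo-2-oxopropyl)phosphonate (CC(=O)C(=[N+]=[N-])P(=O)(OC)OC)
Why: Ohira–Bestmann variant of the Seyferth–Gilbert homologation converts the enolisable aldehyde into the terminal alkyne with one added carbon under mild carbonate/methanol conditions.

Step 7
Reactants: 12 vinyl bromide; 13 chromium hexacarbonyl
Product: 16 pentacarbonyl[methoxy(vinyl)carbene]chromium, via vinyllithium 14 (not isolated), via lithium acylchromate 15 (not isolated)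
Conditions: t-BuLi (2 equiv), Et2O, −78 °C; then 13, Et2O, −78 → 0 °C; then MeOTf, CH2Cl2, −20 → 0 °C; cold silica filtration (pentane), used at once
Reagents that add atoms: methyl trifluoromethanesulfonate (COS(=O)(=O)C(F)(F)F)
Why: Fischer carbene synthesis: bromine–lithium exchange, addition of vinyllithium to a CO ligand and O-methylation of the acylate by a hard methylating agent; the complex is kept cold and used fresh because the parent vinyl complex polymerises readily.

Step 8
Reactants: 11 1-(benzyloxy)-2-[4-(but-3-yn-1-yl)phenoxy]-4-[2-(3-methoxyphenyl)ethyl]benzene; 16 pentacarbonyl[methoxy(vinyl)carbene]chromium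
Product: 18 2-[2-(4-{2-(benzyloxy)-5-[2-(3-methoxyphenyl)ethyl]phenoxy}phenyl)ethyl]-4-methoxyphenol, via tricarbonylchromium arene complex 17 (not isolated)
Conditions: 16 (2 equiv, in portions), THF (0.05 M), 45–50 °C, Ar; then air, Et2O, rt
Reagents that add atoms: none
Why: Thermal loss of one CO from 16 opens a site for the alkyne, which inserts into the Cr=C bond to give an η1:η3-vinylcarbene; migratory CO insertion then gives an η4-dienylketene, whose 6π-electrocyclisation and enolisation deliver the phenol as its Cr(CO)3 complex 17, from which air releases 18. The closest known reaction type is the Dötz benzannulation of alkenyl(alkoxy)carbene chromium complexes with terminal alkynes, of which this is a direct case. Ring D is closed by the 6π-electrocyclic closure of the dienylketene (bond C1–C6), after bond C4–C3 (carbene carbon to alkyne CH) and bond C2–C1 (substituted alkyne carbon to CO) have formed at chromium, a formal [3+2+1] assembly. No stereocentre is created. The step needs regiocontrol of alkyne insertion, and the terminal alkyne secures it sterically: the alkyne hydrogen, not the CH2CH2Ar chain, takes the internal vinylcarbene position that is pressed against a CO ligand, so the chain-bearing carbon becomes the chromium-bound carbon that captures CO and the chain ends ortho to the new OH and para-related OMe/OH are set. The aryl ethers and the benzyl ether are inert at 50 °C, and the labile partner 16 is used in excess so that the valuable alkyne is consumed.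

Step 9
Reactants: 18 2-[2-(4-{2-(benzyloxy)-5-[2-(3-methoxyphenyl)ethyl]phenoxy}phenyl)ethyl]-4-methoxyphenol
Product: 19 2-[2-(4-{2-(benzyloxy)-5-[2-(3-methoxyphenyl)ethyl]phenoxy}phenyl)ethyl]cyclohexa-2,5-diene-1,4-dione
Conditions: CAN (2.2 equiv), MeCN/H2O, 0 °C, 10 min
Reagents that add atoms: water (O)
Why: Oxidative demethylation with ceric ammonium nitrate: the para-methoxyphenol is the most easily oxidised ring, water adds at C4 of the oxidised ring and methanol is lost, while the ring A anisole and the ring B catechol diether should survive the short cold exposure.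

Step 10
Reactants: 19 2-[2-(4-{2-(benzyloxy)-5-[2-(3-methoxyphenyl)ethyl]phenoxy}phenyl)ethyl]cyclohexa-2,5-diene-1,4-dione
Product: 20 2-[2-(4-{2-hydroxy-5-[2-(3-methoxyphenyl)ethyl]phenoxy}phenyl)ethyl]benzene-1,4-diol (target)
Conditions: H2 (1 atm), 10% Pd/C, EtOAc, rt; work-up under Ar
Reagents that add atoms: none
Why: Catalytic hydrogenation reduces the quinone to the hydroquinone and cleaves the benzyl aryl ether by hydrogenolysis in one operation; the diaryl ether, the aryl methyl ether and the bibenzyl chains are inert.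

**Compound list**

1 | 3-bromo-4-hydroxybenzaldehyde | O=Cc1ccc(O)c(Br)c1 | starting material
2 | 4-(benzyloxy)-3-bromobenzaldehyde | O=Cc1ccc(OCc2ccccc2)c(Br)c1 | intermediate
3 | (3-methoxybenzyl)triphenylphosphonium chloride | [Cl-].COc1cccc(C[P+](c2ccccc2)(c2ccccc2)c2ccccc2)c1 | starting material
4 | (3-methoxybenzylidene)triphenylphosphorane (ylide, not isolated) | COc1cccc(C=P(c2ccccc2)(c2ccccc2)c2ccccc2)c1 | intermediate
5 | 1-(benzyloxy)-2-bromo-4-[2-(3-methoxyphenyl)ethenyl]benzene, E/Z mixture | COc1cccc(C=Cc2ccc(OCc3ccccc3)c(Br)c2)c1 | intermediate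
6 | 1-(benzyloxy)-2-bromo-4-[2-(3-methoxyphenyl)ethyl]benzene | COc1cccc(CCc2ccc(OCc3ccccc3)c(Br)c2)c1 | intermediate
7 | methyl 3-(4-hydroxyphenyl)propanoate | COC(=O)CCc1ccc(O)cc1 | starting material
8 | methyl 3-(4-{2-(benzyloxy)-5-[2-(3-methoxyphenyl)ethyl]phenoxy}phenyl)propanoate | COc1cccc(CCc2ccc(OCc3ccccc3)c(Oc3ccc(CCC(=O)OC)cc3)c2)c1 | intermediate
9 | diisobutylaluminium hemiacetal of ester 8 (not isolated) | COc1cccc(CCc2ccc(OCc3ccccc3)c(Oc3ccc(CCC(OC)O[Al](CC(C)C)CC(C)C)cc3)c2)c1 | intermediate
10 | 3-(4-{2-(benzyloxy)-5-[2-(3-methoxyphenyl)ethyl]phenoxy}phenyl)propanal | COc1cccc(CCc2ccc(OCc3ccccc3)c(Oc3ccc(CCC=O)cc3)c2)c1 | intermediate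
11 | 1-(benzyloxy)-2-[4-(but-3-yn-1-yl)phenoxy]-4-[2-(3-methoxyphenyl)ethyl]benzene | COc1cccc(CCc2ccc(OCc3ccccc3)c(Oc3ccc(CCC#C)cc3)c2)c1 | intermediate
12 | vinyl bromide | C=CBr | starting material
13 | chromium hexacarbonyl | O=C=[Cr](=C=O)(=C=O)(=C=O)(=C=O)=C=O | starting material
14 | vinyllithium (not isolated) | [Li]C=C | intermediate
15 | lithium pentacarbonyl(1-oxidoprop-2-en-1-ylidene)chromate, the acylchromate (not isolated) | [Li+].[O-]C(C=C)=[Cr](=C=O)(=C=O)(=C=O)(=C=O)=C=O | intermediate
16 | pentacarbonyl[methoxy(vinyl)carbene]chromium | COC(C=C)=[Cr](=C=O)(=C=O)(=C=O)(=C=O)=C=O | intermediate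
17 | tricarbonylchromium complex of phenol 18, η6 on ring D, written with a dot-separated Cr(CO)3 fragment (not isolated) | COc1cccc(CCc2ccc(OCc3ccccc3)c(Oc3ccc(CCc4cc(OC)ccc4O)cc3)c2)c1.O=C=[Cr](=C=O)=C=O | intermediate
18 | 2-[2-(4-{2-(benzyloxy)-5-[2-(3-methoxyphenyl)ethyl]phenoxy}phenyl)ethyl]-4-methoxyphenol | COc1cccc(CCc2ccc(OCc3ccccc3)c(Oc3ccc(CCc4cc(OC)ccc4O)cc3)c2)c1 | intermediate
19 | 2-[2-(4-{2-(benzyloxy)-5-[2-(3-methoxyphenyl)ethyl]phenoxy}phenyl)ethyl]cyclohexa-2,5-diene-1,4-dione | COc1cccc(CCc2ccc(OCc3ccccc3)c(Oc3ccc(CCC4=CC(=O)C=CC4=O)cc3)c2)c1 | intermediate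
20 | 2-[2-(4-{2-hydroxy-5-[2-(3-methoxyphenyl)ethyl]phenoxy}phenyl)ethyl]benzene-1,4-diol | COc1cccc(CCc2ccc(O)c(Oc3ccc(CCc4cc(O)ccc4O)cc3)c2)c1 | target

**Step count**

Total: 10 steps. Longest linear sequence: 9 steps (1 → 2 → 5 → 6 → 8 → 10 → 11 → 18 → 19 → 20); step 7 is a one-step side branch that joins at step 8.

**Steps most likely to fail**

Step 8. The vinylcarbene complex may oligomerise or lose its carbene ligand faster than it takes up the alkyne, and the alkyne may be incorporated twice or polymerise, so that little ring D forms. The fallback sets out from 6 and comes back at 19; it brings ring D in preformed as a 2,5-dimethoxyphenyl unit. 4-(Benzyloxy)benzyl chloride and PPh3 (toluene, reflux) give [4-(benzyloxy)benzyl]triphenylphosphonium chloride F1. Wittig reaction of F1 with 2,5-dimethoxybenzaldehyde (KOtBu, THF) gives 2-{2-[4-(benzyloxy)phenyl]ethenyl}-1,4-dimethoxybenzene F2 as an E/Z mixture. Hydrogenation (H2, Pd/C, EtOAc) saturates the alkene and removes the benzyl group to give 4-[2-(2,5-dimethoxyphenyl)ethyl]phenol F3. Ullmann coupling of F3 with bromide 6 under the conditions of step 4 gives 1-(benzyloxy)-2-{4-[2-(2,5-dimethoxyphenyl)ethyl]phenoxy}-4-[2-(3-methoxyphenyl)ethyl]benzene F4. CAN in MeCN/H2O at 0 °C should demethylate the 1,4-dimethoxy ring oxidatively to quinone 19, and the route resumes at step 10.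

Step 7. The parent vinyl complex may polymerise or add to itself in a conjugate sense during O-methylation, concentration and filtration, so that no usable carbene reaches step 8. The fallback sets out from 13 and comes back at 18; it uses a stable silylvinyl complex as surrogate. (E)-(2-Bromovinyl)trimethylsilane and t-BuLi (Et2O, −78 °C) give (E)-[2-(trimethylsilyl)vinyl]lithium F5. Addition of F5 to 13 gives the lithium acylchromate F6, and MeOTf gives pentacarbonyl{methoxy[(E)-2-(trimethylsilyl)vinyl]carbene}chromium F7, which should tolerate chromatography and storage. Benzannulation of F7 with alkyne 11 (THF, 50 °C) is expected to pass through a cyclohexadienone that carries silicon on its sp3 carbon and aromatises by a 1,3-shift of silicon from carbon to oxygen. This gives the chromium tricarbonyl complex of the aryl silyl ether F8 and, after exposure to air, the aryl trimethylsilyl ether of 18 F9. K2CO3 in MeOH cleaves the silyl ether to phenol 18.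

Step 4. Oxidative addition of copper to the electron-rich, ortho-benzyloxy bromide may be slow, so that protodebromination and carbonate-mediated ester cleavage outrun C–O coupling. The fallback sets out from 6 and comes back at 8; it reverses the polarity of the coupling. Pd-catalysed hydroxylation of 6 (Pd2(dba)3, tBuXPhos, KOH, dioxane/H2O, 100 °C) gives 2-(benzyloxy)-5-[2-(3-methoxyphenyl)ethyl]phenol F10. Chan–Lam coupling of F10 with commercial [4-(3-methoxy-3-oxopropyl)phenyl]boronic acid (Cu(OAc)2, pyridine, 4 Å MS, CH2Cl2, air, rt) gives ester 8.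

**Further compounds**

F1 | step 8 | [4-(benzyloxy)benzyl]triphenylphosphonium chloride | [Cl-].c1ccc(COc2ccc(C[P+](c3ccccc3)(c3ccccc3)c3ccccc3)cc2)cc1
F2 | step 8 | 2-{2-[4-(benzyloxy)phenyl]ethenyl}-1,4-dimethoxybenzene, E/Z mixture | COc1ccc(OC)c(C=Cc2ccc(OCc3ccccc3)cc2)c1
F3 | step 8 | 4-[2-(2,5-dimethoxyphenyl)ethyl]phenol | COc1ccc(OC)c(CCc2ccc(O)cc2)c1
F4 | step 8 | 1-(benzyloxy)-2-{4-[2-(2,5-dimethoxyphenyl)ethyl]phenoxy}-4-[2-(3-methoxyphenyl)ethyl]benzene | COc1cccc(CCc2ccc(OCc3ccccc3)c(Oc3ccc(CCc4cc(OC)ccc4OC)cc3)c2)c1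
F5 | step 7 | (E)-[2-(trimethylsilyl)vinyl]lithium | [Li]/C=C/[Si](C)(C)C
F6 | step 7 | lithium pentacarbonyl[(E)-1-oxido-3-(trimethylsilyl)prop-2-en-1-ylidene]chromate | [Li+].[O-]C(/C=C/[Si](C)(C)C)=[Cr](=C=O)(=C=O)(=C=O)(=C=O)=C=O
F7 | step 7 | pentacarbonyl{methoxy[(E)-2-(trimethylsilyl)vinyl]carbene}chromium | COC(/C=C/[Si](C)(C)C)=[Cr](=C=O)(=C=O)(=C=O)(=C=O)=C=O
F8 | step 7 | tricarbonylchromium complex of aryl silyl ether F9, η6 on ring D, written with a dot-separated Cr(CO)3 fragment | COc1cccc(CCc2ccc(OCc3ccccc3)c(Oc3ccc(CCc4cc(OC)ccc4O[Si](C)(C)C)cc3)c2)c1.O=C=[Cr](=C=O)=C=O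
F9 | step 7 | trimethylsilyl ether of phenol 18 | COc1cccc(CCc2ccc(OCc3ccccc3)c(Oc3ccc(CCc4cc(OC)ccc4O[Si](C)(C)C)cc3)c2)c1
F10 | step 4 | 2-(benzyloxy)-5-[2-(3-methoxyphenyl)ethyl]phenol | COc1cccc(CCc2ccc(OCc3ccccc3)c(O)c2)c1
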